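The data stem from a simulated flask with made-up constants.

| flask | X | Z | E | remark | time |
|---|---|---|---|---|---|
| blue | 0.25 M | 0.50 M (fed, over 15 s) | 1 M | the very flask that is asked about, followed so far; the fed solution adds 1.0 times the starting volume |  |
| amber | 0.50 M | 0.50 M (fed, over 15 s) | 1 M | run made earlier; the fed solution adds 1.0 times the starting volume |  |
| flask | 0.25 M | 0.500 M (fed, over 15 s) | 1.00 M | the fed solution adds 1.0 times the starting volume | 4.0 min |

| run | time / s | G / % | X / % |
|---|---|---|---|
| blue | 40.0 | 14.1 | 69.8 |
| blue | 50.0 | 17.2 | 64.0 |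
| blue | 80.0 | 22.6 | 50.5 |
| blue | 120 | 25.7 | 37.1 |
| amber | 40.0 | 13.9 | 70.9 |
| amber | 50.0 | 15.8 | 65.3 |
| amber | 80.0 | 22.2 | 50.7 |
| amber | 90.0 | 22.5 | 45.7 |

(each reading ± 1 percentage point)

- charges are per starting volume, the dose included; the dosed solution carries all of it

1. the moment within 4.0 min at which there is most G
2. the amount of G, in percent of the X charged, at that time
3. the first time at which G reaches 13%, in the same percent, in min

Watch one ratio.

1. Blue is the flask you take over. The feed of Z ended at 15 s. At 120 s it read X 37.1% and G 25.7%, so 37.2% of the X charged sits in forms nobody has read.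
2. Divide G gained by X lost between readings, and time drops out. In blue this ratio, the instantaneous yield averaged over a span, reads 0.440 from 40.0 s to 80.0 s, then 0.231 up to 120 s.
3. My reckoning: drawn straight against [X] through the middles of those spans, the ratio reaches zero at 25.7% of the X charged. Call this the stop level. Below that [X] the line turns negative, so on this reckoning G falls. With readings good to 1 percentage point, it is a rough level.
4. Carrying X on at 0.00771 s⁻¹, as read from the last two blue readings, my estimate puts blue at the stop level near 2.79 min.
5. Leave [X] alone: amber, at twice blue's [X], read G 22.2% at 80.0 s against blue's 22.6%.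
6. The forecast gives 26.5% at 2.5 min, and 0.62 min for the first time asked, on the ground that “X + G falls steadily”. My time is later than its time.

**Result**

    L → J (k = 0.0527 s⁻¹)
    E + G → Q (k = 0.0122 M⁻¹ s⁻¹)
    E + L → D (k = 0.408 M⁻¹ s⁻¹)
    X ⇌ L (K = 0.0801, k = 0.0105 s⁻¹)
    Z + L → G (k = 1.65 M⁻¹ s⁻¹)

Blue gives 25.7% at 2.45 min and first reaches the level asked at 0.620 min, as the forecast said within its margins. At the best time X stands at 28.2%, against the stop level of 25.7%, and from then to 4.00 min the ratio is −0.209. The neighbouring flask with [E] at 0.60 M, its other charges as in blue, has a best of 35.9%, more than the forecast's 26.5%. Taken from the charge to 4.00 min, the ratio in that neighbour is 0.407, against 0.258 in blue, and the neighbour then holds X at 13.7% and G at 35.1%.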